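Its constants are assumed; the rest is arithmetic.

Both exits of the intermediate are first order in it, so no charge moves their split. Of what leaves the intermediate, the fraction f goes to target:

f = 0.032 min⁻¹ / (0.032 min⁻¹ + 0.017 min⁻¹) = 0.653

With this substrate charge, then, target stays under f times the charge, 0.327 M. I must choose the partner charge for the next run, and what can still change is the substrate lost to homo dimer.

    substrate + partner ⇌ intermediate (K1 = 3.2 M⁻¹, k1 = 0.52 M⁻¹ min⁻¹)
    intermediate → target (k2 = 0.032 min⁻¹)
    2 substrate → homo dimer (k3 = 0.033 M⁻¹ min⁻¹)
    intermediate → decomposed reagent (k4 = 0.017 min⁻¹)

the same everywhere: substrate 0.50 M; time 2.0 h

| flask | partner |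
|---|---|
| amber | 0.400 M |
| red | 0.600 M |
| teal | 1.00 M |

- in percentages every species weighs as the substrate in it: one homo dimer counts as two
- a step written with two of one species runs at k times the square of its concentration and takes two of it each time
- "hardly changes" means that all values lie within two and a half points (for a concentration: within two and a half percent of the largest)
- run time (amber): 2.0 h

* [target] at the end for amber, red, teal, in this order
* the course of these numbers from the first flask to the last (falls, then rises / rises, then falls / hardly changes / falls all the way / rises all the way)

Free substrate sets the order here. Homo dimer goes with its square, the exit through the intermediate with its first power. Binding has a forward half-life of 0.056 h in amber, shorter than the intermediate's half-life 14.1 min, so I let binding reach equilibrium first. Let x be the bound amount, K the equilibrium constant of binding, and R the rate of leaving through the intermediate over the rate of loss to homo dimer: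

x = K([substrate charged] − x)([partner charged] − x)

R = (sum of the two exit constants) · K · [partner] / (two · dimer constant · [substrate])

amber: x = 0.197 M, R = 1.59

red: x = 0.260 M, R = 3.37

teal: x = 0.339 M, R = 9.77

R, this selectivity factor of exit over dimer, gives a dimer share of 1/(1+R) if I hold it fixed, which is an approximation. I then reckon as if all the substrate had gone its way by 2.0 h, which is a simplification and not a claim about the flask:

[target] ≈ f · [substrate charged] · R/(1+R)

This gives 0.201 M, 0.252 M and 0.296 M. Teal stands higher than red, so I would charge teal.

The forecast gives 0.197 M, 0.253 M and 0.29 M, and says the row rises all the way, on the ground that “More partner holds more substrate as intermediate and away from dimerisation”.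

The simulation gives 0.190 M, 0.244 M and 0.290 M: the row rises all the way.

In amber, homo dimer stands at 31.4% at 2.00 h, less than the 38.6% that R gave, and R read from that flask at that time, exit rate over dimer rate, is 4.70, higher than the 1.59 after binding. In teal, R of 9.77 gives a dimer share of 9.29%, and the flask holds 8.81% at 2.00 h.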